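The δ-lactone ring of each half is cut [3+3]: aryl carbon C8a and benzylic C4, 1,3-related on the benzene ring, are joined to the ends of the C1(=O)–O2–C3 triad. In one pot a lithiated ethyl carbamate acylates a Weinreb amide (C3–C4), then ortho-lithiation next to the C8 oxygen and a 1,5 O→C carbamoyl shift put C1 on C8a. The step exploits the local C2 symmetry of the 6,7,8-trioxygenated ring (both ortho positions of the precursor, a 3,5-bis(MOM-oxy)-4-methoxybenzamide, are equivalent) and the C8 oxygen as director. One dione monomer then serves both halves: DKR transfer hydrogenation sets C3/C4, Mitsunobu inversion forges the benzylic aryl ether.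

Key step: step 4

Remarks and assumptions
- Isochroman-1-one numbering is used throughout: C1 (C=O), O2, C3 (CHMe), C4 (benzylic), C4a, C5–C8, C8a.
- C3 of the 1,4-diones 12 and 13 and of the dione half of 15 is α to the C4 ketone and configurationally labile. These compounds are carried as racemates or epimer mixtures, and both stereocentres of each lactone are fixed only in steps 7 and 9.
- The sense of the transfer hydrogenation is assumed from the usual aryl-ketone facial model for the (S,S)-TsDPEN–Ru catalyst, which here corresponds to the 4R carbinol. Should the sense be opposite, the (R,R) complex is used in steps 7 and 9.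

Step 1
Reactants: 1 methyl 3,5-dihydroxy-4-methoxybenzoate
Product: 2 methyl 4-methoxy-3,5-bis(methoxymethoxy)benzoate
Conditions: MOMCl, i-Pr2NEt, CH2Cl2, 0 °C → rt
Reagents that add atoms: chloromethyl methyl ether, COCCl
Why: Double O-alkylation of the two equivalent phenols (Williamson-type acetal ether formation); the MOM groups tolerate the organolithium steps and later act as ortho-directors.

Step 2
Reactants: 2 methyl 4-methoxy-3,5-bis(methoxymethoxy)benzoate
Product: 3 N,4-dimethoxy-3,5-bis(methoxymethoxy)-N-methylbenzamide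
Conditions: MeNH(OMe)·HCl, i-PrMgCl, THF, −20 → 0 °C
Reagents that add atoms: N,O-dimethylhydroxylamine hydrochloride, CNOC.Cl
Why: Weinreb amide formation by aminolysis of the methyl ester with the chloromagnesium amide made in the flask; no stereocentre is involved.

Step 3
Reactants: 4 N,N-diisopropylcarbamoyl chloride; 5 ethanol
Product: 6 ethyl N,N-diisopropylcarbamate
Conditions: pyridine, DMAP (cat.), EtOH as solvent, reflux
Reagents that add atoms: none
Why: Nucleophilic acyl substitution (O-carbamoylation) of ethanol gives the hindered carbamate whose C=O later becomes lactone carbon C1.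

Step 4
Reactants: 6 ethyl N,N-diisopropylcarbamate; 3 N,4-dimethoxy-3,5-bis(methoxymethoxy)-N-methylbenzamide
Product: 11 6-(2-hydroxypropanoyl)-3-methoxy-2,4-bis(methoxymethoxy)-N,N-di(propan-2-yl)benzamide (racemic), via 1-lithioethyl N,N-diisopropylcarbamate 7 (not isolated), via lithium hemiaminal alkoxide adduct 8 (not isolated), via ring-lithiated adduct 9 (not isolated), via rearranged dilithium alkoxide 10 (not isolated)
Conditions: s-BuLi, TMEDA, Et2O, −78 °C; then 3, −78 °C; then s-BuLi, −78 → −20 °C; aq NH4Cl
Reagents that add atoms: none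
Why: s-BuLi/TMEDA removes an O–CH2 proton of 6 to give the dipole-stabilised α-oxy carbanion 7, which acylates 3 to the chelated tetrahedral adduct 8 (C3–C4 bond); a second charge of s-BuLi lithiates 8 at the ring carbon between the OMOM group and the side chain (9), and the aryllithium attacks the carbamate carbonyl with 1,5 O→C carbamoyl migration (C1–C8a bond, 10), work-up releasing the C4 ketone. The closest known reactions are the acylation of α-lithiated O-alkyl carbamates, ortho-lithiation directed by OMOM and an in situ α-amino alkoxide, and the anionic homo-Fries carbamoyl shift; only their telescoping into one pot is new. No ring is closed in the product: the carbamoyl transfer passes through a six-membered cyclic tetrahedral intermediate (6-exo-trig attack) that opens at the C1–O2 bond, and the lactone is closed by O2 on C1 in step 5. C3 is formed racemic on purpose (TMEDA, no chiral ligand) because it becomes α to the C4 ketone and is reset by dynamic kinetic resolution in steps 7 and 9; C4 leaves the step as a carbonyl. The step needs regioselective ring metalation and deprotonation rather than addition by s-BuLi: the two ring hydrogens of 8 are equivalent by symmetry and both flanked by an OMOM oxygen, the ketone is masked as the Weinreb chelate, and the diisopropylcarbamoyl group resists intermolecular attack.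

Step 5
Reactants: 11 6-(2-hydroxypropanoyl)-3-methoxy-2,4-bis(methoxymethoxy)-N,N-di(propan-2-yl)benzamide
Product: 12 6,8-dihydroxy-7-methoxy-3-methylisochromane-1,4-dione (racemic)
Conditions: 6 M aq HCl, 1,4-dioxane, 80 °C; then toluene azeotrope
Reagents that add atoms: none
Why: Aqueous acid cleaves both MOM acetals and converts the hindered amide into the δ-lactone by intramolecular acyl substitution (6-exo-trig attack of the C3 hydroxyl, assisted by the ortho keto group through its pseudo-acid form), with the protonated amine as leaving group.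

Step 6
Reactants: 12 6,8-dihydroxy-7-methoxy-3-methylisochromane-1,4-dione
Product: 13 7-methoxy-6,8-bis(methoxymethoxy)-3-methylisochromane-1,4-dione (racemic)
Conditions: MOMCl, i-Pr2NEt, n-Bu4NI (cat.), CH2Cl2, 0 → 40 °C
Reagents that add atoms: chloromethyl methyl ether, COCCl
Why: O-alkylation of both phenols (the chelated 8-OH needs iodide catalysis and warming) so that the later alcohol carries no competing phenol in the Mitsunobu step.

Step 7
Reactants: 13 7-methoxy-6,8-bis(methoxymethoxy)-3-methylisochromane-1,4-dione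
Product: 14 (3R,4R)-4-hydroxy-7-methoxy-6,8-bis(methoxymethoxy)-3-methylisochroman-1-one
Conditions: RuCl(p-cymene)[(S,S)-TsDPEN] (2 mol%), HCO2H/Et3N (5:2), EtOAc, 30 °C
Reagents that add atoms: none
Why: Noyori-type asymmetric transfer hydrogenation under dynamic kinetic resolution: C3 epimerises through the enol while the Ru hydride reduces the (3R)-ketone from the face anti to the methyl group, which should give the cis-(3R,4R) alcohol (C4 set by the catalyst, C3 by the cis preference of the reduction).

Step 8
Reactants: 14 (3R,4R)-4-hydroxy-7-methoxy-6,8-bis(methoxymethoxy)-3-methylisochroman-1-one; 12 6,8-dihydroxy-7-methoxy-3-methylisochromane-1,4-dione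
Product: 15 (3R,4S)-4-[(8-hydroxy-7-methoxy-3-methyl-1,4-dioxoisochroman-6-yl)oxy]-7-methoxy-6,8-bis(methoxymethoxy)-3-methylisochroman-1-one (epimer mixture at C3 of the dione half)
Conditions: PPh3, DIAD, THF, 0 °C → rt
Reagents that add atoms: none
Why: Mitsunobu etherification: the alkoxyphosphonium of 14 is displaced by the non-chelated, most acidic 6-OH phenol of 12 with SN2 inversion at C4 (4R → 4S); the 8-OH of 12 is hydrogen-bonded to the lactone carbonyl and 12 carries no alcohol.

Step 9
Reactants: 15 (3R,4S)-4-[(8-hydroxy-7-methoxy-3-methyl-1,4-dioxoisochroman-6-yl)oxy]-7-methoxy-6,8-bis(methoxymethoxy)-3-methylisochroman-1-one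
Product: 16 (3R,4S)-4-{[(3R,4R)-4,8-dihydroxy-7-methoxy-3-methyl-1-oxoisochroman-6-yl]oxy}-7-methoxy-6,8-bis(methoxymethoxy)-3-methylisochroman-1-one
Conditions: RuCl(p-cymene)[(S,S)-TsDPEN] (3 mol%), HCO2H/Et3N (5:2), CH2Cl2, 30 °C
Reagents that add atoms: none
Why: A second Noyori-type transfer hydrogenation under dynamic kinetic resolution should converge both C3 epimers of the dione half to the cis-(3R,4R) hydroxy lactone under catalyst control; the (3R,4S) half has no enolisable or reducible site.

Step 10
Reactants: 16 (3R,4S)-4-{[(3R,4R)-4,8-dihydroxy-7-methoxy-3-methyl-1-oxoisochroman-6-yl]oxy}-7-methoxy-6,8-bis(methoxymethoxy)-3-methylisochroman-1-one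
Product: 17 (3R,4S)-4-{[(3R,4R)-4,8-dihydroxy-7-methoxy-3-methyl-1-oxoisochroman-6-yl]oxy}-6,8-dihydroxy-7-methoxy-3-methylisochroman-1-one (CNP0139537.4)
Conditions: 3 M aq HCl, THF, 45 °C
Reagents that add atoms: none
Why: Acidic hydrolysis of the two MOM acetals; the benzylic aryl ether and the benzylic alcohol are deactivated towards ionisation by the ortho lactone carbonyl and should survive.

Compound list
1 | methyl 3,5-dihydroxy-4-methoxybenzoate | COC(=O)c1cc(O)c(OC)c(O)c1 | starting material
2 | methyl 4-methoxy-3,5-bis(methoxymethoxy)benzoate | COCOc1cc(C(=O)OC)cc(OCOC)c1OC | intermediate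
3 | N,4-dimethoxy-3,5-bis(methoxymethoxy)-N-methylbenzamide | COCOc1cc(C(=O)N(C)OC)cc(OCOC)c1OC | intermediate
4 | N,N-diisopropylcarbamoyl chloride | CC(C)N(C(C)C)C(=O)Cl | starting material
5 | ethanol | CCO | starting material
6 | ethyl N,N-diisopropylcarbamate | CCOC(=O)N(C(C)C)C(C)C | intermediate
7 | 1-lithioethyl N,N-diisopropylcarbamate (racemic, TMEDA complex) | CC([Li])OC(=O)N(C(C)C)C(C)C | intermediate
8 | lithium 2-[(diisopropylcarbamoyl)oxy]-1-[methoxy(methyl)amino]-1-[4-methoxy-3,5-bis(methoxymethoxy)phenyl]propan-1-olate | [Li]OC(N(C)OC)(c1cc(OCOC)c(OC)c(OCOC)c1)C(C)OC(=O)N(C(C)C)C(C)C | intermediate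
9 | ring-2-lithio derivative of 8 | [Li]OC(N(C)OC)(c1cc(OCOC)c(OC)c(OCOC)c1[Li])C(C)OC(=O)N(C(C)C)C(C)C | intermediate
10 | dilithium dialkoxide after the 1,5 O→C carbamoyl shift | [Li]OC(C)C(O[Li])(N(C)OC)c1cc(OCOC)c(OC)c(OCOC)c1C(=O)N(C(C)C)C(C)C | intermediate
11 | 6-(2-hydroxypropanoyl)-3-methoxy-2,4-bis(methoxymethoxy)-N,N-di(propan-2-yl)benzamide (racemic) | CC(O)C(=O)c1cc(OCOC)c(OC)c(OCOC)c1C(=O)N(C(C)C)C(C)C | intermediate
12 | 6,8-dihydroxy-7-methoxy-3-methylisochromane-1,4-dione (racemic) | CC1OC(=O)c2c(O)c(OC)c(O)cc2C1=O | intermediate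
13 | 7-methoxy-6,8-bis(methoxymethoxy)-3-methylisochromane-1,4-dione (racemic) | CC1OC(=O)c2c(OCOC)c(OC)c(OCOC)cc2C1=O | intermediate
14 | (3R,4R)-4-hydroxy-7-methoxy-6,8-bis(methoxymethoxy)-3-methylisochroman-1-one | COCOc1cc2c(c(OCOC)c1OC)C(=O)O[C@H](C)[C@@H]2O | intermediate
15 | (3R,4S)-4-[(8-hydroxy-7-methoxy-3-methyl-1,4-dioxoisochroman-6-yl)oxy]-7-methoxy-6,8-bis(methoxymethoxy)-3-methylisochroman-1-one | COCOc1cc2c(c(OCOC)c1OC)C(=O)O[C@H](C)[C@H]2Oc1cc2c(c(O)c1OC)C(=O)OC(C)C2=O | intermediate
16 | (3R,4S)-4-{[(3R,4R)-4,8-dihydroxy-7-methoxy-3-methyl-1-oxoisochroman-6-yl]oxy}-7-methoxy-6,8-bis(methoxymethoxy)-3-methylisochroman-1-one | COCOc1cc2c(c(OCOC)c1OC)C(=O)O[C@H](C)[C@H]2Oc1cc2c(c(O)c1OC)C(=O)O[C@H](C)[C@@H]2O | intermediate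
17 | (3R,4S)-4-{[(3R,4R)-4,8-dihydroxy-7-methoxy-3-methyl-1-oxoisochroman-6-yl]oxy}-6,8-dihydroxy-7-methoxy-3-methylisochroman-1-one | COc1c(O)cc2c(c1O)C(=O)O[C@H](C)[C@H]2Oc1cc2c(c(O)c1OC)C(=O)O[C@H](C)[C@@H]2O | target

Total step count: 10
Longest linear sequence: 9 steps (1, 2, 4, 5, 6, 7, 8, 9, 10); step 3 is a one-step side branch.

Steps most likely to fail

1. Step 4. The ring deprotonation of the crowded tetrahedral adduct may be slow, or s-BuLi may instead attack the N–OMe unit or cause the adduct to collapse, so that the aryllithium needed for the carbamoyl shift is not formed cleanly. Fallback, from 1 back to 11: bromination of 1 (NBS, MeCN, 0 °C) should give methyl 2-bromo-3,5-dihydroxy-4-methoxybenzoate F1. Protection as in step 1 gives methyl 2-bromo-4-methoxy-3,5-bis(methoxymethoxy)benzoate F2, and aminolysis as in step 2 gives 2-bromo-N,4-dimethoxy-3,5-bis(methoxymethoxy)-N-methylbenzamide F3. Acylation of 7 with F3 gives the bromo tetrahedral adduct F4. t-BuLi (2 equiv, −78 °C) then generates aryllithium 9 by bromine–lithium exchange (Parham-type) instead of deprotonation; 9 rearranges to 10 and work-up rejoins the route at 11.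

2. Step 5. Cleavage of the hindered diisopropylamide may be sluggish, or the α-ketol may transpose under hot acid and close to a five-membered lactone (ring contraction to a phthalide). Fallback, from 11 back to 13: O-methylation of the amide oxygen of 11 with trimethyloxonium tetrafluoroborate (2,6-di-tert-butylpyridine, CH2Cl2, rt) gives the O-methyl imidatonium tetrafluoroborate F5. The C3 hydroxyl adds to the activated carbon, and aqueous NaHCO3 then releases diisopropylamine and methanol, giving the MOM-protected dione 13 without Brønsted acid or heat. Dione 12 for step 8 is then made from part of 13 with aq HCl/THF at room temperature.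

3. Step 8. The activated benzylic alcohol may undergo anti-elimination towards the conjugated isocoumarin, partial ionisation may erode the inversion, or the acidic C3–H of 12 may compete with the phenol. Fallback, from 14 back to 15: sulfonylation of 14 (Ms2O, Et3N, CH2Cl2, −30 °C) gives (3R,4R)-7-methoxy-6,8-bis(methoxymethoxy)-3-methyl-1-oxoisochroman-4-yl methanesulfonate F6. This is displaced by the preformed cesium 6-phenoxide of 12 F7 (Cs2CO3, 1 equiv, DMF, 0 °C) in a Williamson-type SN2 reaction with inversion, rejoining the route at 15.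

Further compounds
F1 | step 4 | methyl 2-bromo-3,5-dihydroxy-4-methoxybenzoate | COC(=O)c1cc(O)c(OC)c(O)c1Br
F2 | step 4 | methyl 2-bromo-4-methoxy-3,5-bis(methoxymethoxy)benzoate | COCOc1cc(C(=O)OC)c(Br)c(OCOC)c1OC
F3 | step 4 | 2-bromo-N,4-dimethoxy-3,5-bis(methoxymethoxy)-N-methylbenzamide | COCOc1cc(C(=O)N(C)OC)c(Br)c(OCOC)c1OC
F4 | step 4 | lithium 1-[2-bromo-4-methoxy-3,5-bis(methoxymethoxy)phenyl]-2-[(diisopropylcarbamoyl)oxy]-1-[methoxy(methyl)amino]propan-1-olate | [Li]OC(N(C)OC)(c1cc(OCOC)c(OC)c(OCOC)c1Br)C(C)OC(=O)N(C(C)C)C(C)C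
F5 | step 5 | O-methyl imidatonium tetrafluoroborate of 11 | CC(O)C(=O)c1cc(OCOC)c(OC)c(OCOC)c1C(OC)=[N+](C(C)C)C(C)C.F[B-](F)(F)F
F6 | step 8 | (3R,4R)-7-methoxy-6,8-bis(methoxymethoxy)-3-methyl-1-oxoisochroman-4-yl methanesulfonate | COCOc1cc2c(c(OCOC)c1OC)C(=O)O[C@H](C)[C@@H]2OS(C)(=O)=O
F7 | step 8 | cesium 8-hydroxy-7-methoxy-3-methyl-1,4-dioxoisochroman-6-olate | CC1OC(=O)c2c(O)c(OC)c([O-])cc2C1=O.[Cs+]
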